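**Strategy.** The route rests on disconnecting C3–C4 (cembrane numbering): the lactone O–CH carbon and the neighbouring tertiary carbinol carbon, two oxygen-bearing carbons of like polarity that lie side by side in the 14-membered ring, with O3 standing 1,3 to the propionate arm on C1. A samarium diiodide ketyl (pinacol) coupling of a C3 aldehyde with a C4 methyl ketone joins them by polarity reversal: in one operation it closes the 14-membered carbocycle, sets C3 and C4, and lets the new C3 alkoxide close the δ-lactone onto a C16 thioester. The precursor is an open-chain epoxy keto aldehyde thioester that already carries C1, C7, C11, C12 and C15.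

Key step: step 13

Remark on numbering and supply: cembrane numbering is used throughout (ring carbons C1–C14; C15–C17 the propionate unit on C1; C18, C19, C20 the one-carbon groups on C4, C8, C12). Hex-1-en-5-yne, S-ethyl propanethioate and both enantiomers of the fructose-derived epoxidation ketone are assumed to be purchasable.

**Step 1**
Reactants: 1 6-methylhept-5-en-2-one; 2 ethane-1,2-diol
Product: 3 2-methyl-2-(4-methylpent-3-en-1-yl)-1,3-dioxolane
Conditions: p-TsOH (cat.), benzene, reflux, Dean–Stark
Reagents that add atoms: none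
Why: Acid-catalysed ketalisation with azeotropic removal of water masks the future C4 ketone against the organolithium and aluminium reagents that follow; no stereocentre is formed.

**Step 2**
Reactants: 3 2-methyl-2-(4-methylpent-3-en-1-yl)-1,3-dioxolane
Product: 4 2-{2-[(2R)-3,3-dimethyloxiran-2-yl]ethyl}-2-methyl-1,3-dioxolane
Conditions: D-fructose-derived Shi ketone (0.3 equiv), KHSO5 (as 2KHSO5·KHSO4·K2SO4), K2CO3, Bu4NHSO4, Na2B4O7/Na2EDTA buffer, MeCN–CH2(OMe)2–H2O, 0 °C
Reagents that add atoms: potassium peroxymonosulfate, [K+].[O-]S(=O)(=O)OO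
Why: Shi asymmetric epoxidation of the trisubstituted olefin through the spiro dioxirane transition state; the D-fructose-derived ketone should deliver oxygen to the face that gives the (R) epoxide, which becomes C7.

**Step 3**
Reactants: 4 2-{2-[(2R)-3,3-dimethyloxiran-2-yl]ethyl}-2-methyl-1,3-dioxolane
Product: 5 (3R)-2-methyl-5-(2-methyl-1,3-dioxolan-2-yl)pent-1-en-3-ol
Conditions: Al(OiPr)3 (1 equiv), toluene, 110 °C; Rochelle-salt work-up
Reagents that add atoms: none
Why: Aluminium alkoxide-mediated isomerisation of a trisubstituted epoxide to an allylic alcohol: syn β-elimination removes a methyl proton and breaks the tertiary C8–O bond, so the C7–O bond and its (R) configuration are untouched.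

**Step 4**
Reactants: 6 hex-1-en-5-yne
Product: 9 (2E)-3-methylhepta-2,6-dien-1-ol, via alkenyldimethylalane 7 (not isolated), via lithium alkenylalanate 8 (not isolated)
Conditions: Me3Al (2.5 equiv), Cp2ZrCl2 (0.25 equiv), CH2Cl2, 0 → 23 °C; then n-BuLi, THF–hexane, −78 °C; (CH2O)n, → 23 °C; H2O
Reagents that add atoms: trimethylaluminium, C[Al](C)C; paraformaldehyde (as formaldehyde), C=O
Why: Negishi zirconium-catalysed carboalumination adds methyl and aluminium syn across the alkyne (methyl to the internal carbon, the alkene being far less reactive), and hydroxymethylation of the alanate with retention fixes the E-trisubstituted C11=C12 olefin.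

**Step 5**
Reactants: 9 (2E)-3-methylhepta-2,6-dien-1-ol
Product: 10 (5E)-7-bromo-5-methylhepta-1,5-diene
Conditions: CBr4, PPh3, CH2Cl2, 0 °C
Reagents that add atoms: carbon tetrabromide, BrC(Br)(Br)Br
Why: Appel bromination; bromide displaces the alkoxyphosphonium group at the primary allylic carbon without transposition, so the E geometry is kept.

**Step 6**
Reactants: 5 (3R)-2-methyl-5-(2-methyl-1,3-dioxolan-2-yl)pent-1-en-3-ol; 10 (5E)-7-bromo-5-methylhepta-1,5-diene
Product: 12 (3R,7E)-8-methyl-4-methylidene-1-(2-methyl-1,3-dioxolan-2-yl)dodeca-7,11-dien-3-ol, via O,C-dilithio derivative 11 (not isolated)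
Conditions: n-BuLi (2.2 equiv), TMEDA, Et2O–hexane, 0 → 23 °C; then 10, THF, −78 → 0 °C; H2O
Reagents that add atoms: none
Why: Alkoxide-directed allylic lithiation of the 2-methylallylic alcohol gives the O,C-dianion, which is C-alkylated at the primary allylic bromide (SN2); the two termini of the 2-substituted allyl anion are equivalent, so a single C9–C10 connectivity results and C7 is not touched.

**Step 7**
Reactants: 12 (3R,7E)-8-methyl-4-methylidene-1-(2-methyl-1,3-dioxolan-2-yl)dodeca-7,11-dien-3-ol
Product: 13 tert-butyl(dimethyl){[(3R,7E)-8-methyl-4-methylidene-1-(2-methyl-1,3-dioxolan-2-yl)dodeca-7,11-dien-3-yl]oxy}silane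
Conditions: TBSCl, imidazole, DMF, 23 °C
Reagents that add atoms: tert-butyldimethylsilyl chloride, CC(C)(C)[Si](C)(C)Cl
Why: Silylation of the secondary allylic alcohol prevents hemiketal formation with the C4 ketone, hydroxyl-directed epoxidation of C8=C19 and attack of O7 on the later epoxide.

**Step 8**
Reactants: 13 tert-butyl(dimethyl){[(3R,7E)-8-methyl-4-methylidene-1-(2-methyl-1,3-dioxolan-2-yl)dodeca-7,11-dien-3-yl]oxy}silane
Product: 14 (5R,9E)-5-[(tert-butyldimethylsilyl)oxy]-10-methyl-6-methylidenetetradeca-9,13-dien-2-one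
Conditions: PPTS (cat.), acetone–H2O, 50 °C
Reagents that add atoms: water, O
Why: Mild acid-catalysed ketal hydrolysis frees the C4 methyl ketone before the acid-sensitive epoxide is introduced; the secondary TBS ether and the olefins should survive.

**Step 9**
Reactants: 14 (5R,9E)-5-[(tert-butyldimethylsilyl)oxy]-10-methyl-6-methylidenetetradeca-9,13-dien-2-one
Product: 15 (5R)-8-[(2S,3S)-3-(but-3-en-1-yl)-3-methyloxiran-2-yl]-5-[(tert-butyldimethylsilyl)oxy]-6-methylideneoctan-2-one
Conditions: L-fructose-derived Shi ketone (enantiomer of the ketone of step 2, 0.3 equiv), KHSO5 (as 2KHSO5·KHSO4·K2SO4, 1.4 equiv), K2CO3, Bu4NHSO4, Na2B4O7/Na2EDTA buffer, MeCN–CH2(OMe)2–H2O, −10 → 0 °C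
Reagents that add atoms: potassium peroxymonosulfate, [K+].[O-]S(=O)(=O)OO
Why: Shi epoxidation is chemoselective for the electron-rich E-trisubstituted C11=C12 over the monosubstituted C1=C2 and the hindered, inductively deactivated C8=C19; the enantiomeric ketone should give the (11S,12S) epoxide under reagent control.

**Step 10**
Reactants: 15 (5R)-8-[(2S,3S)-3-(but-3-en-1-yl)-3-methyloxiran-2-yl]-5-[(tert-butyldimethylsilyl)oxy]-6-methylideneoctan-2-one; 16 (E)-but-2-enal
Product: 17 (2E)-5-[(2S,3S)-3-{(4R)-4-[(tert-butyldimethylsilyl)oxy]-3-methylidene-7-oxooctyl}-2-methyloxiran-2-yl]pent-2-enal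
Conditions: second-generation Hoveyda–Grubbs catalyst RuCl2(H2IMes)(=CH–C6H4-2-OiPr) (5 mol %), 16 (5 equiv), CH2Cl2, 40 °C
Reagents that add atoms: none
Why: Olefin cross-metathesis of the only monosubstituted alkene with crotonaldehyde gives the E-enal (C1=C2–C3HO); the 1,1-disubstituted C8=C19, the epoxide and the ketone do not take part.

**Step 11**
Reactants: 18 S-ethyl propanethioate
Product: 19 {[(1Z)-1-(ethylsulfanyl)prop-1-en-1-yl]oxy}trimethylsilane
Conditions: LiN(iPr)2, THF, −78 °C; Me3SiCl, −78 → 0 °C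
Reagents that add atoms: chlorotrimethylsilane, C[Si](C)(C)Cl
Why: Kinetic enolisation through the cyclic transition state places methyl trans to the enolate oxygen, and O-silylation gives the (Z)-silyl ketene thioacetal.

**Step 12**
Reactants: 17 (2E)-5-[(2S,3S)-3-{(4R)-4-[(tert-butyldimethylsilyl)oxy]-3-methylidene-7-oxooctyl}-2-methyloxiran-2-yl]pent-2-enal; 19 {[(1Z)-1-(ethylsulfanyl)prop-1-en-1-yl]oxy}trimethylsilane
Product: 20 S-ethyl (2S,3R)-5-[(2S,3S)-3-{(4R)-4-[(tert-butyldimethylsilyl)oxy]-3-methylidene-7-oxooctyl}-2-methyloxiran-2-yl]-2-methyl-3-(2-oxoethyl)pentanethioate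
Conditions: (2S,5S)-5-benzyl-2-tert-butyl-3-methylimidazolidin-4-one·CF3CO2H (20 mol %), CH2Cl2–i-PrOH, H2O (2 equiv), −55 °C
Reagents that add atoms: none
Why: Iminium-catalysed enantioselective Mukaiyama–Michael addition: the benzyl group shields one face of the E-iminium ion, so the (2S,5S) catalyst should give (1R), and the open transition state with the (Z)-ketene thioacetal should give the 2,3-syn adduct, that is (15S); hydrolysis releases the C3 aldehyde.

**Step 13**
Reactants: 20 S-ethyl (2S,3R)-5-[(2S,3S)-3-{(4R)-4-[(tert-butyldimethylsilyl)oxy]-3-methylidene-7-oxooctyl}-2-methyloxiran-2-yl]-2-methyl-3-(2-oxoethyl)pentanethioate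
Product: 22 (1R,3R,4S,7R,11S,12S,15S)-7-[(tert-butyldimethylsilyl)oxy]-11,12-epoxy-4-hydroxycembr-8(19)-en-16,3-olide, via macrocyclic 3,4-diol thioester 21 (not isolated)
Conditions: SmI2 (4 equiv), THF, syringe-pump addition of 20 to a final 0.002 M, −78 → 23 °C; aq. NaHCO3/Na2S2O3
Reagents that add atoms: none
Why: SmI2 transfers one electron to the aldehyde, which is reduced far faster than the methyl ketone or the thioester, and the C3 samarium ketyl adds to the samarium-bound C4 ketone; a second electron gives the samarium diolate of 21, an intramolecular pinacol coupling whose closest known type is the pinacol macrocyclisation of keto aldehydes to 14-membered cembranoid 3,4-diols. Two rings close: the 14-membered carbocycle by 14-exo-trig addition of the C3 ketyl to the C4 carbonyl carbon under high dilution, and the δ-lactone by 6-exo-trig acyl substitution of the C3 samarium alkoxide on the C16 thioester with loss of ethanethiolate. C3 and C4 are the new stereocentres: their relative configuration should be set by the five-membered chelate in which one trivalent samarium holds both oxygens, which places the ring bonds C2–C3 and C4–C5 cis (the cis-diol the target requires). The configuration of C3 relative to C1 should be set by the resident C1 centre, whose thioester carbonyl can bind the same samarium so that C3–O and the C15 arm take up the chair-like cis-1,3 arrangement of the later lactone. The step needs chemoselectivity (aldehyde before ketone; no HMPA, so that neither ketyl–olefin cyclisation onto C8=C19 nor epoxide deoxygenation competes), cyclisation instead of dimerisation (slow addition, high dilution) and the facial selectivity just described. The (3R) diolate lactonises to the δ-lactone in which C14 on C1, C4 on C3 and the C15 methyl are all equatorial.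

**Step 14**
Reactants: 22 (1R,3R,4S,7R,11S,12S,15S)-7-[(tert-butyldimethylsilyl)oxy]-11,12-epoxy-4-hydroxycembr-8(19)-en-16,3-olide
Product: 23 (1R,3R,4S,7R,11S,12S,15S)-11,12-epoxy-4,7-dihydroxycembr-8(19)-en-16,3-olide (target)
Conditions: Bu4NF, AcOH (1 equiv each), THF, 0 → 23 °C
Reagents that add atoms: none
Why: Fluoride-mediated desilylation frees the C7 alcohol; buffering with acetic acid should spare the lactone and the epoxide.

**Compound list**

1 | 6-methylhept-5-en-2-one | CC(=O)CCC=C(C)C | starting material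
2 | ethane-1,2-diol | OCCO | starting material
3 | 2-methyl-2-(4-methylpent-3-en-1-yl)-1,3-dioxolane | CC(C)=CCCC1(C)OCCO1 | intermediate
4 | 2-{2-[(2R)-3,3-dimethyloxiran-2-yl]ethyl}-2-methyl-1,3-dioxolane | CC1(CC[C@H]2OC2(C)C)OCCO1 | intermediate
5 | (3R)-2-methyl-5-(2-methyl-1,3-dioxolan-2-yl)pent-1-en-3-ol | C=C(C)[C@H](O)CCC1(C)OCCO1 | intermediate
6 | hex-1-en-5-yne | C=CCCC#C | starting material
7 | [(1E)-2-methylhexa-1,5-dien-1-yl]dimethylalane | C=CCC/C(C)=C/[Al](C)C | intermediate (not isolated)
8 | lithium butyl[(1E)-2-methylhexa-1,5-dien-1-yl]dimethylalanate | [Li+].C=CCC/C(C)=C/[Al-](C)(C)CCCC | intermediate (not isolated)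
9 | (2E)-3-methylhepta-2,6-dien-1-ol | C=CCC/C(C)=C/CO | intermediate
10 | (5E)-7-bromo-5-methylhepta-1,5-diene | C=CCC/C(C)=C/CBr | intermediate
11 | O,C-dilithio derivative of 5 (lithium alkoxide, 2-(lithiomethyl)allyl) | [Li]CC(=C)[C@H](O[Li])CCC1(C)OCCO1 | intermediate (not isolated)
12 | (3R,7E)-8-methyl-4-methylidene-1-(2-methyl-1,3-dioxolan-2-yl)dodeca-7,11-dien-3-ol | C=CCC/C(C)=C/CCC(=C)[C@H](O)CCC1(C)OCCO1 | intermediate
13 | tert-butyl(dimethyl){[(3R,7E)-8-methyl-4-methylidene-1-(2-methyl-1,3-dioxolan-2-yl)dodeca-7,11-dien-3-yl]oxy}silane | C=CCC/C(C)=C/CCC(=C)[C@H](O[Si](C)(C)C(C)(C)C)CCC1(C)OCCO1 | intermediate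
14 | (5R,9E)-5-[(tert-butyldimethylsilyl)oxy]-10-methyl-6-methylidenetetradeca-9,13-dien-2-one | C=CCC/C(C)=C/CCC(=C)[C@H](O[Si](C)(C)C(C)(C)C)CCC(C)=O | intermediate
15 | (5R)-8-[(2S,3S)-3-(but-3-en-1-yl)-3-methyloxiran-2-yl]-5-[(tert-butyldimethylsilyl)oxy]-6-methylideneoctan-2-one | C=C(CC[C@@H]1O[C@@]1(C)CCC=C)[C@H](O[Si](C)(C)C(C)(C)C)CCC(C)=O | intermediate
16 | (E)-but-2-enal | C/C=C/C=O | starting material
17 | (2E)-5-[(2S,3S)-3-{(4R)-4-[(tert-butyldimethylsilyl)oxy]-3-methylidene-7-oxooctyl}-2-methyloxiran-2-yl]pent-2-enal | C=C(CC[C@@H]1O[C@@]1(C)CC/C=C/C=O)[C@H](O[Si](C)(C)C(C)(C)C)CCC(C)=O | intermediate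
18 | S-ethyl propanethioate | CCC(=O)SCC | starting material
19 | {[(1Z)-1-(ethylsulfanyl)prop-1-en-1-yl]oxy}trimethylsilane | C/C=C(\SCC)O[Si](C)(C)C | intermediate
20 | S-ethyl (2S,3R)-5-[(2S,3S)-3-{(4R)-4-[(tert-butyldimethylsilyl)oxy]-3-methylidene-7-oxooctyl}-2-methyloxiran-2-yl]-2-methyl-3-(2-oxoethyl)pentanethioate | C=C(CC[C@@H]1O[C@@]1(C)CC[C@H](CC=O)[C@H](C)C(=O)SCC)[C@H](O[Si](C)(C)C(C)(C)C)CCC(C)=O | intermediate
21 | S-ethyl (1R,3R,4S,7R,11S,12S,15S)-7-[(tert-butyldimethylsilyl)oxy]-11,12-epoxy-3,4-dihydroxycembr-8(19)-ene-16-thioate (formed as its samarium diolate) | C=C1CC[C@@H]2O[C@@]2(C)CC[C@H](C[C@@H](O)[C@@](C)(O)CC[C@H]1O[Si](C)(C)C(C)(C)C)[C@H](C)C(=O)SCC | intermediate (not isolated)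
22 | (1R,3R,4S,7R,11S,12S,15S)-7-[(tert-butyldimethylsilyl)oxy]-11,12-epoxy-4-hydroxycembr-8(19)-en-16,3-olide | C=C1CC[C@@H]2O[C@@]2(C)CC[C@@H]2C[C@@H](OC(=O)[C@H]2C)[C@@](C)(O)CC[C@H]1O[Si](C)(C)C(C)(C)C | intermediate
23 | (1R,3R,4S,7R,11S,12S,15S)-11,12-epoxy-4,7-dihydroxycembr-8(19)-en-16,3-olide (CNP0262409.1) | C=C1CC[C@@H]2O[C@@]2(C)CC[C@@H]2C[C@@H](OC(=O)[C@H]2C)[C@@](C)(O)CC[C@H]1O | target

**Step count.** Total: 14 steps. Longest linear sequence: 11 steps (steps 1–3, 6–10, 12–14).

**Steps most likely to fail**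

Step 13 (key step). Ring closure may lose out to intermolecular pinacol dimerisation or to plain reduction of the aldehyde. The Lewis-acidic trivalent samarium salts may open the epoxide, and facial selectivity at C3/C4 may be poor. The fallback installs the epoxide last and closes the ring with titanium; it sets out from 14 and comes back to the route at 22. Ketone 14 is taken without epoxidation into cross-metathesis with 16 (conditions of step 10) to give (2E,6E,11R)-11-[(tert-butyldimethylsilyl)oxy]-6-methyl-10-methylidene-14-oxopentadeca-2,6-dienal F1. Mukaiyama–Michael addition of 19 (conditions of step 12) gives the epoxide-free keto aldehyde thioester F2. Low-valent titanium pinacol coupling (TiCl3, Zn–Cu, DME, high dilution, 25 °C; then DBU to complete lactonisation), the established way to 14-membered cembranoid 3,4-diols, gives the macrocyclic lactone F3 with the 11,12-olefin intact. Epoxidation of that remaining trisubstituted olefin with the L-fructose-derived ketone and KHSO5 then gives 22.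

Step 12. Simple diastereoselection at C15 may be poor (anti instead of syn) even when C1 is set correctly by the catalyst. The fallback sets C15 under thermodynamic control; it sets out from 17 and comes back at 22. The addition of 19 to 17 is run without regard for C15. The adduct containing the (2R,3R) thioester F4 is cyclised as in step 13 to the C15-epimeric lactone F5. Equilibration through the lactone enolate (DBU, toluene, 60 °C) should then favour 22, in which the C15 methyl is equatorial and trans to the C1 substituent.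

Step 6. Allylic lithiation may be incomplete, and the allyllithium may scramble with the allylic bromide (SN2′ attack, halogen–metal exchange) or be O-alkylated. The fallback forms the same C9–C10 bond by enolate alkylation; it sets out from 5 and 10 and comes back at 13. Alcohol 5 is silylated (TBSCl, imidazole) to the TBS ether F6. Ozonolysis of its only olefin (O3, CH2Cl2–MeOH, −78 °C; Me2S) gives the α-silyloxy methyl ketone F7. The kinetic lithium enolate at the methyl group (LiN(iPr)2, THF, −78 °C) is alkylated with 10 to give ketone F8. Wittig methylenation (Ph3P=CH2, THF, 0 °C) of the C8 ketone then gives 13.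

**Further compounds**

F1 | step 13 | (2E,6E,11R)-11-[(tert-butyldimethylsilyl)oxy]-6-methyl-10-methylidene-14-oxopentadeca-2,6-dienal | O=C/C=C/CC/C(C)=C/CCC(=C)[C@H](O[Si](C)(C)C(C)(C)C)CCC(C)=O
F2 | step 13 | S-ethyl (2S,3R,6E,11R)-11-[(tert-butyldimethylsilyl)oxy]-2,6-dimethyl-10-methylidene-14-oxo-3-(2-oxoethyl)pentadec-6-enethioate | C=C(CC/C=C(\C)CC[C@H](CC=O)[C@H](C)C(=O)SCC)[C@H](O[Si](C)(C)C(C)(C)C)CCC(C)=O
F3 | step 13 | (1R,3R,4S,7R,11E,15S)-7-[(tert-butyldimethylsilyl)oxy]-4-hydroxycembra-8(19),11-dien-16,3-olide | C=C1CC/C=C(\C)CC[C@@H]2C[C@@H](OC(=O)[C@H]2C)[C@@](C)(O)CC[C@H]1O[Si](C)(C)C(C)(C)C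
F4 | step 12 | S-ethyl (2R,3R)-5-[(2S,3S)-3-{(4R)-4-[(tert-butyldimethylsilyl)oxy]-3-methylidene-7-oxooctyl}-2-methyloxiran-2-yl]-2-methyl-3-(2-oxoethyl)pentanethioate | C=C(CC[C@@H]1O[C@@]1(C)CC[C@H](CC=O)[C@@H](C)C(=O)SCC)[C@H](O[Si](C)(C)C(C)(C)C)CCC(C)=O
F5 | step 12 | (1R,3R,4S,7R,11S,12S,15R)-7-[(tert-butyldimethylsilyl)oxy]-11,12-epoxy-4-hydroxycembr-8(19)-en-16,3-olide | C=C1CC[C@@H]2O[C@@]2(C)CC[C@@H]2C[C@@H](OC(=O)[C@@H]2C)[C@@](C)(O)CC[C@H]1O[Si](C)(C)C(C)(C)C
F6 | step 6 | tert-butyl(dimethyl){[(3R)-2-methyl-5-(2-methyl-1,3-dioxolan-2-yl)pent-1-en-3-yl]oxy}silane | C=C(C)[C@H](O[Si](C)(C)C(C)(C)C)CCC1(C)OCCO1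
F7 | step 6 | (3R)-3-[(tert-butyldimethylsilyl)oxy]-5-(2-methyl-1,3-dioxolan-2-yl)pentan-2-one | CC(=O)[C@H](O[Si](C)(C)C(C)(C)C)CCC1(C)OCCO1
F8 | step 6 | (3R,7E)-3-[(tert-butyldimethylsilyl)oxy]-8-methyl-1-(2-methyl-1,3-dioxolan-2-yl)dodeca-7,11-dien-4-one | C=CCC/C(C)=C/CCC(=O)[C@H](O[Si](C)(C)C(C)(C)C)CCC1(C)OCCO1
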